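**Retrosynthetic overview**
1. Target ⇐ bis-O-sulfation of the hydroquinone ⇐ CAN/dithionite unmasking of the dimethyl ether 25; the last ring (A′) is closed by intramolecular McMurry coupling of keto-aldehyde 24.
2. Quaternary C9′ ⇐ two enolate alkylations of the (S)-pulegone-derived ketone 21: first with iodide 18 (fragment union), then axial MeI.
3. Iodide 18 ⇐ Eschenmoser–Claisen [3,3] rearrangement of allylic alcohol 14: the C6–O stereocentre is relayed to the quaternary C4 and the alkene moves to C5=C6.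
4. Alcohol 14 ⇐ enone 13 ⇐ cuprate addition/aldol annulation (ring A) on cyclohexenone 10 ⇐ (R)-pulegone (α′-benzylation, α′-methylation, retro-aldol, carbonyl transposition).
5. Ring order: ring B (from (R)-pulegone) → ring A (aldol) → [3,3] → ring B′ (from (S)-pulegone) attached → ring A′ (McMurry).

Assumption: the SMILES is taken literally (8-Me trans to 9-Me; 5′-H cis to 8′/9′-Me), both pulegone enantiomers are bought, and the product is the free bis(hydrogen sulfate) (best stored as its Na salt). Numbering: aryl decalin C1–C10 (C9 bears CH2Ar, C4 bears the linker); terminal decalin primed (C9′ bears the linker, C4′ is gem-dimethyl).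

**Step 1**
Reactants: 1 (R)-(+)-pulegone; 2 2,5-dimethoxybenzyl bromide
Product: 3 (2S,3R)-2-(2,5-dimethoxybenzyl)-3-methyl-6-(propan-2-ylidene)cyclohexan-1-one (major, benzyl trans to Me)
Conditions: LDA, THF, −78 °C; then 2, −78 → −20 °C
Reagents that add atoms: 2,5-dimethoxybenzyl bromide, COc1ccc(OC)c(CBr)c1
Why: Kinetic α′-deprotonation of the enone (the other α-carbon is blocked by the isopropylidene) and SN2 enolate benzylation; this centre is re-enolised in step 2.

**Step 2**
Reactants: 3; 4 iodomethane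
Product: 5 (2R,3R)-2-(2,5-dimethoxybenzyl)-2,3-dimethyl-6-(propan-2-ylidene)cyclohexan-1-one
Conditions: LDA, THF, −78 °C; MeI, DMPU, −78 → 0 °C
Reagents that add atoms: iodomethane, CI
Why: Second α′-enolate alkylation; A(1,2) strain puts the neighbouring ring methyl pseudoaxial and MeI enters anti to it, so the new Me is trans and ArCH2 cis to the pool methyl (sets C9).

**Step 3**
Reactants: 5
Product: 6 (2R,3R)-2-(2,5-dimethoxybenzyl)-2,3-dimethylcyclohexan-1-one
Conditions: 3 M HCl, dioxane–H2O, reflux, acetone distilled off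
Reagents that add atoms: none
Why: Acid-mediated hydration/retro-aldol removes the isopropylidene blocking group (as in pulegone → 3-methylcyclohexanone); neither stereocentre is epimerisable.

**Step 4**
Reactants: 6; 7 N-phenylbis(trifluoromethanesulfonimide)
Product: 8 (5R,6R)-6-(2,5-dimethoxybenzyl)-5,6-dimethylcyclohex-1-en-1-yl triflate
Conditions: KHMDS, THF, −78 °C; PhNTf2, −78 → 0 °C
Reagents that add atoms: PhNTf2, O=S(=O)(N(c1ccccc1)S(=O)(=O)C(F)(F)F)C(F)(F)F
Why: Only one α-carbon is enolisable, so enolate O-triflation gives a single enol triflate.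

**Step 5**
Reactants: 8
Product: 9 (3R,4R)-3-(2,5-dimethoxybenzyl)-3,4-dimethylcyclohex-1-ene
Conditions: Pd(OAc)2 (5 mol %), PPh3, HCO2H, n-Bu3N, DMF, 60 °C
Reagents that add atoms: none
Why: Pd-catalysed formate hydrogenolysis of the vinyl triflate gives the alkene regiospecifically.

**Step 6**
Reactants: 9
Product: 10 (4R,5R)-4-(2,5-dimethoxybenzyl)-4,5-dimethylcyclohex-2-en-1-one
Conditions: Rh2(cap)4 (1 mol %), t-BuOOH, K2CO3, CH2Cl2, rt
Reagents that add atoms: tert-butyl hydroperoxide, CC(C)(C)OO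
Why: Allylic C–H oxidation; the only allylic C–H bonds are at C6 (the other allylic carbon is quaternary), so the ketone is transposed 1,3 to give the enone.

**Step 7**
Reactants: 10; 11 2-(3-chloropropyl)-2-methyl-1,3-dioxolane
Product: 12 (3R,4R,5R)-4-(2,5-dimethoxybenzyl)-4,5-dimethyl-3-[3-(2-methyl-1,3-dioxolan-2-yl)propyl]cyclohexan-1-one
Conditions: 11, Mg, THF, reflux; then CuBr·SMe2 (20 mol %), TMSCl, THF, −78 → −30 °C; K2CO3/MeOH work-up
Reagents that add atoms: 2-(3-chloropropyl)-2-methyl-1,3-dioxolane, CC1(CCCCl)OCCO1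
Why: Cu-catalysed conjugate addition; axial attack trans to the 5-methyl and anti to the pseudoaxial CH2Ar on the γ-carbon sets C10 (H-10 cis to CH2Ar).

**Step 8**
Reactants: 12
Product: 13 (3R,4R,4aS)-4-(2,5-dimethoxybenzyl)-3,4,8-trimethyl-3,4,4a,5,6,7-hexahydronaphthalen-1(2H)-one
Conditions: 2 M HCl, THF, rt; then KOH, MeOH, 60 °C
Reagents that add atoms: none
Why: Ketal hydrolysis then intramolecular aldol condensation closes ring A; only the C5→C4 six-ring closure can dehydrate (the alternative is a bridgehead alkene), and C10 is not enolisable.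

**Step 9**
Reactants: 13
Product: 14 (1S,3R,4R,4aS)-4-(2,5-dimethoxybenzyl)-3,4,8-trimethyl-1,2,3,4,4a,5,6,7-octahydronaphthalen-1-ol (6α-OH, axial)
Conditions: L-Selectride, THF, −78 °C; NaOH/H2O2 work-up
Reagents that add atoms: none
Why: 1,2-Reduction of the β,β-disubstituted enone; ring B is locked with H-10 axial, so the axial C8 methyl blocks the α-face and hydride enters from the β-face, giving the α-alcohol.

**Step 10 (key step)**
Reactants: 14; 15 N,N-dimethylacetamide dimethyl acetal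
Product: 16 2-[(1S,4aS,5R,6R)-5-(2,5-dimethoxybenzyl)-1,5,6-trimethyl-1,2,3,4,4a,5,6,7-octahydronaphthalen-1-yl]-N,N-dimethylacetamide
Conditions: 15 (5 equiv), xylenes, 140 °C, MeOH removed
Reagents that add atoms: N,N-dimethylacetamide dimethyl acetal, CC(OC)(OC)N(C)C
Why: Eschenmoser–Claisen [3,3] rearrangement; suprafacial transfer from the axial C6–O to the α-face of C4 creates the quaternary centre (CH2CONMe2 α, Me β) and places the alkene at C5=C6.

**Step 11**
Reactants: 16
Product: 17 2-[(1S,4aS,5R,6R)-5-(2,5-dimethoxybenzyl)-1,5,6-trimethyl-1,2,3,4,4a,5,6,7-octahydronaphthalen-1-yl]ethan-1-ol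
Conditions: LiH2N·BH3, THF, 0 → 23 °C
Reagents that add atoms: none
Why: Lithium amidotrihydroborate reduces the tertiary amide to the primary alcohol without touching the alkene.

**Step 12**
Reactants: 17
Product: 18 (1S,4aS,5R,6R)-5-(2,5-dimethoxybenzyl)-1-(2-iodoethyl)-1,5,6-trimethyl-1,2,3,4,4a,5,6,7-octahydronaphthalene
Conditions: I2, PPh3, imidazole, CH2Cl2, 0 °C → rt
Reagents that add atoms: iodine, II
Why: Appel-type iodination of an unhindered primary alcohol.

**Step 13**
Reactants: 19 (S)-(−)-pulegone; 20 2-(2-bromoethyl)-1,3-dioxolane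
Product: 21 (2R,5S)-2-[4-(1,3-dioxolan-2-yl)-2-methylbutan-2-yl]-5-methylcyclohexan-1-one (trans)
Conditions: 20, Mg, THF, 25 °C; CuBr·SMe2 (10 mol %), TMSCl, THF, −40 → 0 °C; then KOH, EtOH, reflux; chromatography
Reagents that add atoms: 2-(2-bromoethyl)-1,3-dioxolane, BrCCC1OCCO1
Why: Cu-catalysed 1,4-addition to the isopropylidene carbon builds the gem-dimethyl C4′; base equilibration gives the diequatorial (menthone-type, about 87:13) ketone, setting C5′ relative to the pool centre C8′.

**Step 14 (fragment union)**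
Reactants: 21 (2.5 equiv); 18
Product: 22 (2R,3S,6R)-6-[4-(1,3-dioxolan-2-yl)-2-methylbutan-2-yl]-3-methyl-2-[2-(octalin-1-yl)ethyl]cyclohexan-1-one (octalinyl = the bicycle of 18; all-equatorial isomer)
Conditions: LDA, THF, −78 °C; 18, HMPA, −78 → 0 °C; then NaOMe, MeOH, rt; excess 21 recovered
Reagents that add atoms: none beyond the two reactants
Why: The kinetic enolate forms on the CH2 side (the other α-H is flanked by the quaternary carbon) and is alkylated by the primary iodide; equilibration gives the all-equatorial ketone.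

**Step 15**
Reactants: 22; 4 iodomethane
Product: 23 (2R,3S,6R)-2,3-dimethyl analogue of 22 with quaternary C9′ (Me cis to the C8′ methyl, fragment chain trans)
Conditions: KHMDS, THF, −78 °C; MeI, −78 → −20 °C
Reagents that add atoms: iodomethane, CI
Why: Enolate alkylation at C9′; the equatorial tert-alkyl group locks the ring and MeI attacks axially (anti to axial H-8′), so Me ends cis to the C8′ methyl and the chain stays equatorial.

**Step 16**
Reactants: 23
Product: 24 keto-aldehyde (dioxolane of 23 converted to CHO)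
Conditions: PPTS, acetone–H2O (10:1), 50 °C
Reagents that add atoms: water, O
Why: Mild acetal hydrolysis unmasks the aldehyde without enolising the hindered ketone (C5′ is preserved).

**Step 17**
Reactants: 24
Product: 25 hydroquinone dimethyl ether (full bis-octalin skeleton)
Conditions: TiCl3(DME)1.5, Zn–Cu, DME, reflux, syringe-pump addition
Reagents that add atoms: none
Why: Intramolecular McMurry coupling of the keto-aldehyde closes ring A′ and fixes the trisubstituted alkene at C1′=C10′.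

**Step 18**
Reactants: 25
Product: 26 hydroquinone (desulfated target)
Conditions: CAN, MeCN–H2O, 0 °C; then aq. Na2S2O4
Reagents that add atoms: water, O (quinone oxygens)
Why: Oxidative demethylation to the quinone followed by dithionite reduction, as for avarol dimethyl ether; the trisubstituted alkenes are untouched.

**Step 19**
Reactants: 26; 27 sulfur trioxide–pyridine
Product: 28 target
Conditions: SO3·pyridine (6 equiv), pyridine, 40 °C; then Dowex 50W (H+), 0 °C (or isolate as disodium salt)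
Reagents that add atoms: sulfur trioxide–pyridine, O=S(=O)=O.c1ccncc1
Why: O-Sulfation of both phenols; no stereocentre is affected.

**Compound list**
1 | (R)-(+)-pulegone | C[C@@H]1CCC(=C(C)C)C(=O)C1 | starting material
2 | 2,5-dimethoxybenzyl bromide | COc1ccc(OC)c(CBr)c1 | starting material
3 | (2S,3R)-2-(2,5-dimethoxybenzyl)-3-methyl-6-(propan-2-ylidene)cyclohexan-1-one | C[C@@H]1CCC(=C(C)C)C(=O)[C@H]1Cc1cc(OC)ccc1OC | intermediate
4 | iodomethane | CI | starting material
5 | (2R,3R)-2-(2,5-dimethoxybenzyl)-2,3-dimethyl-6-(propan-2-ylidene)cyclohexan-1-one | C[C@@H]1CCC(=C(C)C)C(=O)[C@]1(C)Cc1cc(OC)ccc1OC | intermediate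
6 | (2R,3R)-2-(2,5-dimethoxybenzyl)-2,3-dimethylcyclohexan-1-one | C[C@@H]1CCCC(=O)[C@]1(C)Cc1cc(OC)ccc1OC | intermediate
7 | N-phenylbis(trifluoromethanesulfonimide) | O=S(=O)(N(c1ccccc1)S(=O)(=O)C(F)(F)F)C(F)(F)F | starting material
8 | (5R,6R)-6-(2,5-dimethoxybenzyl)-5,6-dimethylcyclohex-1-en-1-yl triflate | C[C@@H]1CCC=C(OS(=O)(=O)C(F)(F)F)[C@]1(C)Cc1cc(OC)ccc1OC | intermediate
9 | (3R,4R)-3-(2,5-dimethoxybenzyl)-3,4-dimethylcyclohex-1-ene | C[C@@H]1CCC=C[C@]1(C)Cc1cc(OC)ccc1OC | intermediate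
10 | (4R,5R)-4-(2,5-dimethoxybenzyl)-4,5-dimethylcyclohex-2-en-1-one | C[C@@H]1CC(=O)C=C[C@]1(C)Cc1cc(OC)ccc1OC | intermediate
11 | 2-(3-chloropropyl)-2-methyl-1,3-dioxolane | CC1(CCCCl)OCCO1 | starting material
12 | (3R,4R,5R)-4-(2,5-dimethoxybenzyl)-4,5-dimethyl-3-[3-(2-methyl-1,3-dioxolan-2-yl)propyl]cyclohexan-1-one | C[C@@H]1CC(=O)C[C@@H](CCCC2(C)OCCO2)[C@]1(C)Cc1cc(OC)ccc1OC | intermediate
13 | (3R,4R,4aS)-4-(2,5-dimethoxybenzyl)-3,4,8-trimethyl-3,4,4a,5,6,7-hexahydronaphthalen-1(2H)-one | C[C@@H]1CC(=O)C2=C(C)CCC[C@H]2[C@]1(C)Cc1cc(OC)ccc1OC | intermediate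
14 | (1S,3R,4R,4aS)-4-(2,5-dimethoxybenzyl)-3,4,8-trimethyl-1,2,3,4,4a,5,6,7-octahydronaphthalen-1-ol | C[C@@H]1C[C@H](O)C2=C(C)CCC[C@H]2[C@]1(C)Cc1cc(OC)ccc1OC | intermediate
15 | N,N-dimethylacetamide dimethyl acetal | CC(OC)(OC)N(C)C | starting material
16 | 2-[(1S,4aS,5R,6R)-5-(2,5-dimethoxybenzyl)-1,5,6-trimethyl-1,2,3,4,4a,5,6,7-octahydronaphthalen-1-yl]-N,N-dimethylacetamide | C[C@@H]1CC=C2[C@@H](CCC[C@@]2(C)CC(=O)N(C)C)[C@]1(C)Cc1cc(OC)ccc1OC | intermediate
17 | 2-[(1S,4aS,5R,6R)-5-(2,5-dimethoxybenzyl)-1,5,6-trimethyl-1,2,3,4,4a,5,6,7-octahydronaphthalen-1-yl]ethan-1-ol | C[C@@H]1CC=C2[C@@H](CCC[C@@]2(C)CCO)[C@]1(C)Cc1cc(OC)ccc1OC | intermediate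
18 | (1S,4aS,5R,6R)-5-(2,5-dimethoxybenzyl)-1-(2-iodoethyl)-1,5,6-trimethyl-1,2,3,4,4a,5,6,7-octahydronaphthalene | C[C@@H]1CC=C2[C@@H](CCC[C@@]2(C)CCI)[C@]1(C)Cc1cc(OC)ccc1OC | intermediate
19 | (S)-(−)-pulegone | C[C@H]1CCC(=C(C)C)C(=O)C1 | starting material
20 | 2-(2-bromoethyl)-1,3-dioxolane | BrCCC1OCCO1 | starting material
21 | (2R,5S)-2-[4-(1,3-dioxolan-2-yl)-2-methylbutan-2-yl]-5-methylcyclohexan-1-one | C[C@H]1CC[C@H](C(C)(C)CCC2OCCO2)C(=O)C1 | intermediate
22 | coupled ketone, (2R,3S,6R)-cyclohexanone bearing 2-[2-(octalinyl)ethyl], 3-Me, 6-(acetal side chain) | C[C@@H]1CC=C2[C@@H](CCC[C@@]2(C)CC[C@H]2C(=O)[C@@H](C(C)(C)CCC3OCCO3)CC[C@@H]2C)[C@]1(C)Cc1cc(OC)ccc1OC | intermediate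
23 | C9′-methylated coupled ketone, (2R,3S,6R) | C[C@@H]1CC=C2[C@@H](CCC[C@@]2(C)CC[C@@]2(C)C(=O)[C@@H](C(C)(C)CCC3OCCO3)CC[C@@H]2C)[C@]1(C)Cc1cc(OC)ccc1OC | intermediate
24 | keto-aldehyde | C[C@@H]1CC=C2[C@@H](CCC[C@@]2(C)CC[C@@]2(C)C(=O)[C@@H](C(C)(C)CCC=O)CC[C@@H]2C)[C@]1(C)Cc1cc(OC)ccc1OC | intermediate
25 | hydroquinone dimethyl ether | C[C@@H]1CC=C2[C@@H](CCC[C@@]2(C)CC[C@@]2(C)C3=CCCC(C)(C)[C@H]3CC[C@@H]2C)[C@]1(C)Cc1cc(OC)ccc1OC | intermediate
26 | hydroquinone (desulfated target) | C[C@@H]1CC=C2[C@@H](CCC[C@@]2(C)CC[C@@]2(C)C3=CCCC(C)(C)[C@H]3CC[C@@H]2C)[C@]1(C)Cc1cc(O)ccc1O | intermediate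
27 | sulfur trioxide–pyridine | O=S(=O)=O.c1ccncc1 | starting material
28 | target | C[C@@H]1CC=C2[C@@H](CCC[C@@]2(C)CC[C@@]2(C)C3=CCCC(C)(C)[C@H]3CC[C@@H]2C)[C@]1(C)Cc1cc(OS(=O)(=O)O)ccc1OS(=O)(=O)O | target

**Totals:** 19 steps; longest linear sequence 18 (steps 1–12, then 14–19).

**Steps most likely to fail, with fallbacks**
- **Step 14 (union by enolate SN2 on a γ-quaternary primary iodide):** elimination, O-alkylation or low conversion are possible. Fallback: oxidise 17 to the aldehyde, aldol-condense it with the kinetic enolate of 21 to the exocyclic enone, then conjugate-reduce (Stryker reagent) to 22, so the bond forms by carbonyl condensation instead of SN2.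
- **Step 10 (Claisen onto a tetrasubstituted alkene carbon):** thermal dehydration of 14 to a diene may compete. Fallback: acetylate 14 and run the anionic Ireland–Claisen (LDA/TMSCl, −78 → 60 °C) to the acid, then LiAlH4 to 17.
- **Step 15 (quaternisation at C9′):** the regioselectivity of enolisation and the axial/equatorial methylation ratio are uncertain, and C5′ could epimerise. Fallback: change the order of events: methylate and then alkylate (S)-pulegone itself at C6 with 18 (second electrophile anti to the ring methyl, as in steps 1–2), then add the acetal Grignard/Cu to the isopropylidene and equilibrate and separate at C5′.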